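## The problem

Compound 25 joins two flavonoid halves through one carbon. C2 of a 4,6-dihydroxybenzofuran-3(2H)-one is also C9' of an 8',9'-dihydrofuro[2,3-h]chromen-4'-one: a kaempferol unit whose C8 is bonded to this carbon and whose O7 closes a five-membered hemiketal ring onto C8', which carries a 4-hydroxyphenyl group. The spiro carbon is fully substituted (O1, the C3 ketone, flavonol C8, and C8') and sits between two arenes that bear oxygen on both sides of each junction, so any bond made to it late will be slow. Only the spiro carbon (S) has to be set by the synthesis. The hemiketal carbon (R) can open to a hydroxy ketone and reclose, so it follows the spiro carbon under thermodynamic control. No other stereocentre exists to relay chirality to the spiro carbon, so its configuration must come from a reagent or catalyst. The hemiketal lies β to the C3 ketone and can fragment in a retro-Claisen sense on base; both stereocentres carry benzylic C–O bonds; seven phenols and the flavonol are prone to oxidation. The end game must therefore be short and neutral. The enabling feature is that the spiro carbon is the central carbon of a masked 1,3-dicarbonyl unit (C3 ketone on one side, C8' at the acyl level on the other) and bears an aryl group with an ortho oxygen (O7), while C3 is tied through the phloroglucinol ring to a second phenolic oxygen (O1). C3, the spiro carbon, C8' and O1 are thus C4, C3, C2 and O1 of a 3-aryl-4-hydroxycoumarin in which O1 and O7 have changed places at the acyl carbon.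

## Retrosynthesis

**25 from 24.** The six phenolic O–H bonds are traced back to benzyl ethers in hexabenzyl hemiketal 24. Methyl ethers would need Lewis acids that ionize the hemiketal, and silyl ethers would not survive the aryl-metal and fluoride steps. Benzyl ethers come off in one neutral hydrogenolysis. The forward step must spare the benzylic C–O bonds at C2 and C8' and the pyranone double bond.

**24 from 20 and 21.** The C8'–aryl bond is cut: the hemiketal is the adduct of an aryl nucleophile (22 or 23, from bromide 21) and aryl lactone 20. The neighbouring cut, C8'–C9' by C-aroylation of a benzofuranone enolate, would have to form the quaternary carbon intermolecularly. Cutting the aryl bond instead returns C8' to the carboxyl level, which the coumarin disguise requires. The forward reaction must add once and to the lactone only; the hemiketal configuration is left to equilibration.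

**20 from 17 (key disconnection).** The O7–C8' acyl bond and the O1–C2 bond are cut together. O1 goes back onto the acyl carbon to give a six-membered chromane-2,4-dione, O7 is capped as a silyl ether, and chlorine takes the place of O1 at the future spiro carbon with the opposite configuration. Cutting O1–C2 alone would ask for an intermolecular etherification at a tertiary carbon, and an oxidative spirocyclization would offer no handle on configuration. Chloride 17 has one stereocentre, and that centre is the α-carbon of a cyclic β-keto lactone. The forward step needs fluoride to free the 7-phenoxide (18), acyl transfer to give 19 faster than loss of chloride, and a clean backside displacement. Triisopropylsilyl is preferred to tert-butyldimethylsilyl on the acidic 7-oxygen because the group must survive an enolate step first.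

**17 from 16.** The C–Cl bond is cut to the flat enol of 3-aryl-4-hydroxycoumarin 16. The stereocentre is thus created on a carbon that already carries all its carbon substituents. A chelating Cu(OTf)2–bisoxazoline catalyst is a weak choice here: the two carbonyl oxygens of 16 are nearly equivalent toward a C2-symmetric Lewis acid, and the real difference between the faces lies in the orthogonal flavonyl ring (silyloxy group on one face, pyranone oxygen on the other). An ion-pairing alkaloid catalyst that wraps around the coumarinate is therefore planned.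

**16 from 15, and 15 from 12 and 14.** The C3–C4 bond is cut (intramolecular Claisen condensation of aryl ester 15), then the ester C–O bond (acid 12 plus salicylate 14). The alternative, a cross-coupling at C3 of a preformed 4-hydroxycoumarin with a flavonol C8 electrophile, would have to make a biaryl-type bond with four ortho substituents. Here that bond is inherited from an unhindered aryl–CH2 bond. The forward reactions are an esterification of a chelated phenol and a 6-exo-trig enolate acylation.

**12 from 11, 9, 8 and 7.** The acetic acid side chain of 12 comes from an allyl group by oxidative cleavage (aldehyde 11, silyl ether 9). The C8–allyl bond of 8 comes from O7 by aromatic Claisen rearrangement of allyl ether 7. This delivers carbon to C8 without a directing group and at the same time leaves O7 as the only free phenol, the oxygen that needs the fluoride-labile group.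

**7 from 1 and 4; 14 from 13.** O7 of kaempferol 1 must be told apart from the other three hydroxyls. This is done through tetraacetate 2, selective thiolysis to 3, Mitsunobu allylation with 4 to give 5, and exchange of acetates for benzyl ethers through 6. Salicylate 14 comes from methyl 2,4,6-trihydroxybenzoate 13 by benzylation of the two non-chelated hydroxyls.

## Roads not taken

**Alternative 1:** The cut runs through O1–C2 and C2–C3 of the benzofuranone, leading to diazo ketone A1 and salicylaldehyde A2. Rh2(OAc)4 with a chiral phosphoric acid would turn A1 into a carbene that inserts into the phenolic O–H of A2. The enol so formed would add to the ortho aldehyde and give 3-hydroxy-2,3-dihydrobenzofuran A3. Oxidation of the carbinol of A3 and hydrogenolysis, after which O7 closes onto the aroyl ketone, would finish the synthesis.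
- Merits: it is the most convergent plan, the aryl ketone that becomes the hemiketal is present from the start, and the end game is shorter. In these respects it is the better road.
- Weak points: the carbene carbon is flanked by a di-ortho-substituted flavonyl ring whose 7-benzyloxy CH2 lies within reach for 1,5 C–H insertion. Wolff rearrangement competes. The O–H of A2 is chelated to its aldehyde. Asymmetric trapping of such enols is established for diazo esters, not for hindered diaryl diazo ketones. The quaternary carbon is formed intermolecularly.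
- Comparison: the chosen plan creates the quaternary centre from a flat enol that already carries every substituent and closes both rings intramolecularly. It pays with a longer linear sequence.

**Alternative 2:** The cut is the O7–C8' acyl bond alone, leading to prochiral malonate A4. A chiral phosphoric acid of the TRIP type would make the 7-hydroxyl attack one of the two enantiotopic tert-butyl esters and give lactone A5. Cleavage of the remaining ester of A5 and Friedel–Crafts acylation of the symmetric aryloxy ring would close the furanone, followed by the same aryl addition and hydrogenolysis.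
- Merits: acid-catalysed desymmetrizing lactonization of hydroxy malonates is a demonstrated reaction class, no tertiary halide is needed, and the symmetric aryloxy ring removes any regiochemical question. For the stereo-setting step its precedent is at least as good as that of the chosen plan.
- Weak points: A4 has a carbon bearing a di-ortho-substituted aryl, an aryloxy group and two bulky esters, so the difficult bond construction is only moved earlier. A phenol is a poor nucleophile, and the aryl-ester lactone can reopen under the acid, eroding selectivity. An acylium ion next to an aryloxy-substituted quaternary carbon tends to lose CO, and the Lewis acid endangers the benzyl ethers.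
- Comparison: the chosen plan assembles its precursor from an arylacetic acid by an ester condensation and needs no strong acid. It has to accept a stereo-setting step with weaker precedent.

**Alternative 3:** The cut runs through O1–C7a and C3–C3a, leading to tertiary hydroxy ester A6, in which the ketal ring and both stereocentres are complete, and aryne precursor A7. CsF would release the aryne from A7. The tertiary alkoxide of A6 would add at the aryne carbon remote from the benzyloxy group, and the aryl anion would close onto the methyl ester, giving methyl ketal A8. Ketal hydrolysis and hydrogenolysis would follow.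
- Merits: the base-sensitive β-keto lactone never exists, no organometallic addition is needed late, and the regiochemistry follows the usual rule for 3-alkoxyarynes. The end game is milder than in the chosen plan.
- Weak points: the nucleophile is a tertiary alkoxide between a ketal and a di-ortho-substituted arene. Aryne oligomerization and protonation of the aryl anion (ether without acylation) compete. A6 itself needs an enantioselective oxidation at a tetrasubstituted carbon next to a second fully substituted carbon, so the stereochemical problem is displaced, not solved.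
- Comparison: the chosen plan reaches its stereocentre from a simple enol and transfers it stereospecifically. It has to set a less gentle end game (step 14) against the mild finish of this road.

Key step: step 13

Assumption: the hemiketal carbon C8' of 24 and 25 epimerizes through the open hydroxy ketone, and the required 8'R configuration (hydroxyl cis to the C3 carbonyl and able to hydrogen-bond to it, aryl cis to O1) is taken to be the thermodynamically preferred one.

## Route

Step 1
Reactants: 1 kaempferol
Product: 2 kaempferol 3,5,7,4'-tetraacetate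
Conditions: Ac2O, pyridine, DMAP (cat.), rt
Reagents that add atoms: acetic anhydride, CC(=O)OC(C)=O
Why: Exhaustive O-acetylation by DMAP-catalysed acyl transfer; excess anhydride also acylates the chelated 5-hydroxyl.

Step 2
Reactants: 2 kaempferol tetraacetate
Product: 3 3,5,4'-tri-O-acetylkaempferol (7-hydroxyl free)
Conditions: PhSH, imidazole, N-methylpyrrolidone, 0 °C
Reagents that add atoms: none
Why: Regioselective thiolysis of a flavonoid peracetate; the 7-oxygen is para to the pyranone carbonyl and gives the best phenoxide leaving group, so imidazole-catalysed acyl transfer to thiophenol should remove only this acetate.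

Step 3
Reactants: 3 3,5,4'-tri-O-acetylkaempferol, 4 allyl alcohol
Product: 5 7-O-allyl-3,5,4'-tri-O-acetylkaempferol
Conditions: PPh3, DIAD, THF, 0 °C to rt
Reagents that add atoms: none
Why: Mitsunobu etherification of an acidic phenol; no free phenoxide is formed, so the remaining acetates cannot migrate before O7 is alkylated.

Step 4
Reactants: 5 7-O-allyl-3,5,4'-tri-O-acetylkaempferol
Product: 7 7-(allyloxy)-3,5-bis(benzyloxy)-2-(4-benzyloxyphenyl)-4H-chromen-4-one, via 7-O-allylkaempferol 6 (not isolated)
Conditions: K2CO3, MeOH/THF, rt, argon; evaporate; BnBr, K2CO3, DMF, 70 °C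
Reagents that add atoms: benzyl bromide, BrCc1ccccc1
Why: Methanolysis of the aryl acetates followed by Williamson benzylation in the same flask; the allyl ether is inert to both, and heat with excess bromide is needed only for the chelated 5-hydroxyl.

Step 5
Reactants: 7 7-O-allyl-3,5,4'-tri-O-benzylkaempferol
Product: 8 8-allyl-3,5-bis(benzyloxy)-2-(4-benzyloxyphenyl)-7-hydroxy-4H-chromen-4-one
Conditions: N,N-diethylaniline, 200 °C
Reagents that add atoms: none
Why: Aromatic Claisen rearrangement; in 7-allyloxy-5-alkoxychromones the [3,3] shift goes to C8 because the C7–C8 bond has the higher double-bond character, and the shift leaves O7 as the only free phenol.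

Step 6
Reactants: 8 8-allyl-7-hydroxy flavonol tribenzyl ether
Product: 9 8-allyl-3,5-bis(benzyloxy)-2-(4-benzyloxyphenyl)-7-(triisopropylsilyloxy)-4H-chromen-4-one
Conditions: TIPSCl, imidazole, DMF, rt to 40 °C
Reagents that add atoms: triisopropylsilyl chloride, CC(C)[Si](Cl)(C(C)C)C(C)C
Why: Silylation of a phenol; the bulky triisopropylsilyl group is chosen because it should resist methoxide and oxygen-to-oxygen migration in step 11 yet still leave with fluoride.

Step 7
Reactants: 9 8-allyl-7-silyloxy flavonol
Product: 11 2-[3,5-bis(benzyloxy)-2-(4-benzyloxyphenyl)-4-oxo-7-(triisopropylsilyloxy)-4H-chromen-8-yl]acetaldehyde, via vicinal diol 10 (not isolated)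
Conditions: OsO4 (cat.), NaIO4, 2,6-lutidine, dioxane/H2O, rt
Reagents that add atoms: osmium tetroxide, O=[Os](=O)(=O)=O (delivers the oxygen atom); sodium periodate, [Na+].[O-]I(=O)(=O)=O (restores the oxidant and cleaves the diol)
Why: Lemieux–Johnson oxidation; the terminal alkene is the only isolated C=C bond, since the pyranone C2=C3 bond is tetrasubstituted and part of a vinylogous ester.

Step 8
Reactants: 11 flavonol-8-ylacetaldehyde
Product: 12 2-[3,5-bis(benzyloxy)-2-(4-benzyloxyphenyl)-4-oxo-7-(triisopropylsilyloxy)-4H-chromen-8-yl]acetic acid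
Conditions: NaClO2, NaH2PO4, 2-methyl-2-butene, t-BuOH/THF/H2O, 0 °C to rt
Reagents that add atoms: sodium chlorite, [Na+].[O-]Cl=O
Why: Pinnick oxidation; chlorous acid oxidizes only the aldehyde, and the alkene scavenger takes up hypochlorous acid before it can chlorinate the electron-rich flavonol ring.

Step 9
Reactants: 13 methyl 2,4,6-trihydroxybenzoate
Product: 14 methyl 4,6-bis(benzyloxy)-2-hydroxybenzoate
Conditions: BnBr (2.1 equiv), K2CO3, acetone, reflux
Reagents that add atoms: benzyl bromide, BrCc1ccccc1
Why: Williamson etherification; the hydroxyl chelated to the ester carbonyl is the least reactive, so two equivalents of bromide should stop at the 4,6-dibenzyl ether.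

Step 10
Reactants: 12 flavonol-8-ylacetic acid, 14 methyl 4,6-bis(benzyloxy)-2-hydroxybenzoate
Product: 15 methyl 4,6-bis(benzyloxy)-2-({[3,5-bis(benzyloxy)-2-(4-benzyloxyphenyl)-4-oxo-7-(triisopropylsilyloxy)-4H-chromen-8-yl]acetyl}oxy)benzoate
Conditions: DCC, DMAP, CH2Cl2, 0 °C to rt
Reagents that add atoms: none
Why: Steglich esterification; DMAP turns the O-acylisourea into an acylpyridinium ion that is reactive enough to acylate the chelated phenol.

Step 11
Reactants: 15 aryl ester
Product: 16 5,7-bis(benzyloxy)-3-[3,5-bis(benzyloxy)-2-(4-benzyloxyphenyl)-4-oxo-7-(triisopropylsilyloxy)-4H-chromen-8-yl]-4-hydroxy-2H-chromen-2-one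
Conditions: LiN(SiMe3)2 (2.5 equiv), THF, −78 to 0 °C; cold dilute HCl
Reagents that add atoms: none
Why: Intramolecular Claisen (Dieckmann-type) condensation, the classical route to 3-aryl-4-hydroxycoumarins: the ester enolate adds 6-exo-trig to the methyl benzoate and deprotonation of the acidic product drives the equilibrium; the hindered aryl–C3 bond is inherited from 12, not formed.

Step 12
Reactants: 16 3-aryl-4-hydroxycoumarin
Product: 17 (3R)-5,7-bis(benzyloxy)-3-[3,5-bis(benzyloxy)-2-(4-benzyloxyphenyl)-4-oxo-7-(triisopropylsilyloxy)-4H-chromen-8-yl]-3-chlorochromane-2,4-dione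
Conditions: NCS (1.05 equiv), (DHQD)2PHAL (10 mol %), toluene, 0 °C
Reagents that add atoms: N-chlorosuccinimide, O=C1CCC(=O)N1Cl
Why: Proposed new method: the acidic enol of 16 should protonate a quinuclidine nitrogen of the bis-alkaloid and form a hydrogen-bonded chiral ammonium coumarinate that is far more nucleophilic toward NCS than free 16, so chlorination at C3 should run through the catalyst-bound ion pair and keep the amine protonated while 16 remains; the flavonyl ring stands orthogonal to the coumarin plane with the silyloxy group over one face, chlorine should enter anti to it, and the catalyst therefore sets C3 by choosing between the two exchanging aryl rotamers. The closest known reactions are the cinchona-alkaloid-catalysed enantioselective α-chlorination of cyclic β-keto esters and 3-aryloxindoles and the alkaloid-catalysed chlorinative dearomatization of 1-substituted 2-naphthols; 3-aryl-4-hydroxycoumarins have not been shown as substrates. Which pseudo-enantiomeric alkaloid, (DHQD)2PHAL or (DHQ)2PHAL, delivers the 3R chloride cannot be predicted and is to be settled by assigning the product.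

Step 13
Reactants: 17 (3R)-3-chloro-3-arylchromane-2,4-dione
Product: 20 (2S)-4,6,3',5'-tetrakis(benzyloxy)-2'-(4-benzyloxyphenyl)spiro[1-benzofuran-2,9'-furo[2,3-h]chromene]-3,4',8'-trione, via desilylated chlorodione phenoxide 18 (not isolated), via chloro aroyl lactone phenoxide 19 (not isolated)
Conditions: Bu4N[Ph3SiF2] (1.1 equiv), THF (0.005 M), −40 to 0 °C
Reagents that add atoms: none
Why: Proposed new method: fluoride removes the triisopropylsilyl group and the 7-phenoxide of 18 adds to the lactone carbonyl of the chromane-2,4-dione (5-exo-trig addition–elimination), which closes the five-membered aryl lactone and releases the 2-acylphenoxide of 19. This phenoxide then displaces chloride from the side opposite the leaving group (5-exo-tet), which closes the benzofuran-3-one ring and creates the spiro carbon. The closest known reactions are the nucleophile-induced ring contraction of 3-halochromane-2,4-diones to benzofuran-3(2H)-one-2-carboxylic acid derivatives, the closure of 2-hydroxyphenacyl halides to benzofuran-3-ones and SN2 displacement with inversion at tertiary α-chloro β-keto esters; new here are the internal phenoxide as trigger and the use of an enantioenriched chloride. The only new stereocentre, the spiro carbon, is controlled by C3 of 17: inversion should turn (3R)-17 into (2S)-20. The step needs acyl transfer to outrun loss of chloride, whether by ionization toward a quinone-methide-like species or by chlorine transfer to a phenoxide. The two carbonyl groups on the chlorinated carbon disfavour ionization, the acyl transfer is intramolecular through a five-membered transition state, and dilute THF with an anhydrous, weakly basic fluoride source holds back ionization and bimolecular chlorine transfer. Attack of the 7-phenoxide on the C4 ketone is reversible and unproductive, and direct displacement of chloride by O7 would need a four-membered ring.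

Step 14
Reactants: 20 spiro keto lactone, 21 1-(benzyloxy)-4-bromobenzene
Product: 24 (2S,8'R)-4,6,3',5'-tetrakis(benzyloxy)-2',8'-bis(4-benzyloxyphenyl)-8'-hydroxy-8'H-spiro[1-benzofuran-2,9'-furo[2,3-h]chromene]-3,4'-dione, via 4-benzyloxyphenyllithium 22 (not isolated), via 4-benzyloxyphenylcerium dichloride 23 (not isolated)
Conditions: 21, n-BuLi, THF, −78 °C; CeCl3, −78 °C; then 20, −78 °C; aq NH4Cl at −78 °C
Reagents that add atoms: none
Why: Single 1,2-addition of an organocerium reagent to a lactone to give a lactol; the aryl lactone is the only carbonyl not deactivated by donor oxygens (the pyranone is a vinylogous ester, the furanone ketone is flanked by the quaternary carbon and two alkoxy groups), and the neighbouring quaternary carbon should block a second addition. On work-up the keto phenol recloses, and C8' settles by ring–chain equilibration with the aryl group cis to O1 and the hydroxyl cis to the C3 carbonyl.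

Step 15
Reactants: 24 hexa-O-benzyl hemiketal
Product: 25 (2S,8'R)-3',4,5',6,8'-pentahydroxy-2',8'-bis(4-hydroxyphenyl)-8'H-spiro[1-benzofuran-2,9'-furo[2,3-h]chromene]-3,4'-dione (CNP0283000.1)
Conditions: H2 (1 atm), Pd/C, THF/MeOH, rt
Reagents that add atoms: none
Why: Hydrogenolysis of six aryl benzyl ethers under neutral conditions; primary benzyl ethers should cleave much faster than the hindered, fully substituted C–O bonds at C2 and C8', and the flavonol double bond is normally left intact; C2 is untouched and C8' keeps its equilibrium configuration.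

## Compound list

1 | kaempferol | O=c1c(O)c(-c2ccc(O)cc2)oc2cc(O)cc(O)c12 | starting material
2 | kaempferol 3,5,7,4'-tetraacetate | O=c1c(OC(C)=O)c(-c2ccc(OC(C)=O)cc2)oc2cc(OC(C)=O)cc(OC(C)=O)c12 | intermediate
3 | 3,5,4'-tri-O-acetylkaempferol | O=c1c(OC(C)=O)c(-c2ccc(OC(C)=O)cc2)oc2cc(O)cc(OC(C)=O)c12 | intermediate
4 | allyl alcohol (prop-2-en-1-ol) | C=CCO | starting material
5 | 7-O-allyl-3,5,4'-tri-O-acetylkaempferol | O=c1c(OC(C)=O)c(-c2ccc(OC(C)=O)cc2)oc2cc(OCC=C)cc(OC(C)=O)c12 | intermediate
6 | 7-O-allylkaempferol (not isolated) | O=c1c(O)c(-c2ccc(O)cc2)oc2cc(OCC=C)cc(O)c12 | intermediate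
7 | 7-(allyloxy)-3,5-bis(benzyloxy)-2-(4-benzyloxyphenyl)-4H-chromen-4-one | O=c1c(OCc2ccccc2)c(-c2ccc(OCc3ccccc3)cc2)oc2cc(OCC=C)cc(OCc3ccccc3)c12 | intermediate
8 | 8-allyl-3,5-bis(benzyloxy)-2-(4-benzyloxyphenyl)-7-hydroxy-4H-chromen-4-one | O=c1c(OCc2ccccc2)c(-c2ccc(OCc3ccccc3)cc2)oc2c(CC=C)c(O)cc(OCc3ccccc3)c12 | intermediate
9 | 8-allyl-3,5-bis(benzyloxy)-2-(4-benzyloxyphenyl)-7-(triisopropylsilyloxy)-4H-chromen-4-one | O=c1c(OCc2ccccc2)c(-c2ccc(OCc3ccccc3)cc2)oc2c(CC=C)c(O[Si](C(C)C)(C(C)C)C(C)C)cc(OCc3ccccc3)c12 | intermediate
10 | 3,5-bis(benzyloxy)-2-(4-benzyloxyphenyl)-8-(2,3-dihydroxypropyl)-7-(triisopropylsilyloxy)-4H-chromen-4-one (racemic, not isolated) | O=c1c(OCc2ccccc2)c(-c2ccc(OCc3ccccc3)cc2)oc2c(CC(O)CO)c(O[Si](C(C)C)(C(C)C)C(C)C)cc(OCc3ccccc3)c12 | intermediate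
11 | 2-[3,5-bis(benzyloxy)-2-(4-benzyloxyphenyl)-4-oxo-7-(triisopropylsilyloxy)-4H-chromen-8-yl]acetaldehyde | O=CCc1c(O[Si](C(C)C)(C(C)C)C(C)C)cc(OCc2ccccc2)c2c(=O)c(OCc3ccccc3)c(-c3ccc(OCc4ccccc4)cc3)oc12 | intermediate
12 | 2-[3,5-bis(benzyloxy)-2-(4-benzyloxyphenyl)-4-oxo-7-(triisopropylsilyloxy)-4H-chromen-8-yl]acetic acid | OC(=O)Cc1c(O[Si](C(C)C)(C(C)C)C(C)C)cc(OCc2ccccc2)c2c(=O)c(OCc3ccccc3)c(-c3ccc(OCc4ccccc4)cc3)oc12 | intermediate
13 | methyl 2,4,6-trihydroxybenzoate | COC(=O)c1c(O)cc(O)cc1O | starting material
14 | methyl 4,6-bis(benzyloxy)-2-hydroxybenzoate | COC(=O)c1c(O)cc(OCc2ccccc2)cc1OCc1ccccc1 | intermediate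
15 | methyl 4,6-bis(benzyloxy)-2-({[3,5-bis(benzyloxy)-2-(4-benzyloxyphenyl)-4-oxo-7-(triisopropylsilyloxy)-4H-chromen-8-yl]acetyl}oxy)benzoate | COC(=O)c1c(OC(=O)Cc2c(O[Si](C(C)C)(C(C)C)C(C)C)cc(OCc3ccccc3)c3c(=O)c(OCc4ccccc4)c(-c4ccc(OCc5ccccc5)cc4)oc23)cc(OCc2ccccc2)cc1OCc1ccccc1 | intermediate
16 | 5,7-bis(benzyloxy)-3-[3,5-bis(benzyloxy)-2-(4-benzyloxyphenyl)-4-oxo-7-(triisopropylsilyloxy)-4H-chromen-8-yl]-4-hydroxy-2H-chromen-2-one | O=c1oc2cc(OCc3ccccc3)cc(OCc3ccccc3)c2c(O)c1-c1c(O[Si](C(C)C)(C(C)C)C(C)C)cc(OCc2ccccc2)c2c(=O)c(OCc3ccccc3)c(-c3ccc(OCc4ccccc4)cc3)oc12 | intermediate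
17 | (3R)-5,7-bis(benzyloxy)-3-[3,5-bis(benzyloxy)-2-(4-benzyloxyphenyl)-4-oxo-7-(triisopropylsilyloxy)-4H-chromen-8-yl]-3-chlorochromane-2,4-dione | O=C1Oc2cc(OCc3ccccc3)cc(OCc3ccccc3)c2C(=O)[C@]1(Cl)c1c(O[Si](C(C)C)(C(C)C)C(C)C)cc(OCc2ccccc2)c2c(=O)c(OCc3ccccc3)c(-c3ccc(OCc4ccccc4)cc3)oc12 | intermediate
18 | tetrabutylammonium 7-phenoxide of (3R)-3-chloro-3-(flavonol-8-yl)chromane-2,4-dione (17 without its silyl group; not isolated) | CCCC[N+](CCCC)(CCCC)CCCC.O=C1Oc2cc(OCc3ccccc3)cc(OCc3ccccc3)c2C(=O)[C@]1(Cl)c1c([O-])cc(OCc2ccccc2)c2c(=O)c(OCc3ccccc3)c(-c3ccc(OCc4ccccc4)cc3)oc12 | intermediate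
19 | tetrabutylammonium salt of (9R)-3,5-bis(benzyloxy)-2-(4-benzyloxyphenyl)-9-chloro-9-[4,6-bis(benzyloxy)-2-oxidobenzoyl]furo[2,3-h]chromene-4,8(9H)-dione (not isolated) | CCCC[N+](CCCC)(CCCC)CCCC.[O-]c1cc(OCc2ccccc2)cc(OCc2ccccc2)c1C(=O)[C@@]1(Cl)C(=O)Oc2cc(OCc3ccccc3)c3c(=O)c(OCc4ccccc4)c(-c4ccc(OCc5ccccc5)cc4)oc3c21 | intermediate
20 | (2S)-4,6,3',5'-tetrakis(benzyloxy)-2'-(4-benzyloxyphenyl)spiro[1-benzofuran-2,9'-furo[2,3-h]chromene]-3,4',8'-trione (penta-O-benzyl spiro keto lactone) | O=C1c2c(OCc3ccccc3)cc(OCc3ccccc3)cc2O[C@@]12c1c(cc(OCc3ccccc3)c3c(=O)c(OCc4ccccc4)c(-c4ccc(OCc5ccccc5)cc4)oc13)OC2=O | intermediate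
21 | 1-(benzyloxy)-4-bromobenzene | Brc1ccc(OCc2ccccc2)cc1 | starting material
22 | 4-benzyloxyphenyllithium (not isolated) | [Li]c1ccc(OCc2ccccc2)cc1 | intermediate
23 | 4-benzyloxyphenylcerium dichloride (not isolated) | Cl[Ce](Cl)c1ccc(OCc2ccccc2)cc1 | intermediate
24 | (2S,8'R)-4,6,3',5'-tetrakis(benzyloxy)-2',8'-bis(4-benzyloxyphenyl)-8'-hydroxy-8'H-spiro[1-benzofuran-2,9'-furo[2,3-h]chromene]-3,4'-dione (hexa-O-benzyl hemiketal) | O=C1c2c(OCc3ccccc3)cc(OCc3ccccc3)cc2O[C@@]12c1c(cc(OCc3ccccc3)c3c(=O)c(OCc4ccccc4)c(-c4ccc(OCc5ccccc5)cc4)oc13)O[C@]2(O)c1ccc(OCc2ccccc2)cc1 | intermediate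
25 | (2S,8'R)-3',4,5',6,8'-pentahydroxy-2',8'-bis(4-hydroxyphenyl)-8'H-spiro[1-benzofuran-2,9'-furo[2,3-h]chromene]-3,4'-dione (CNP0283000.1) | O=C1c2c(O)cc(O)cc2O[C@@]12c1c(cc(O)c3c(=O)c(O)c(-c4ccc(O)cc4)oc13)O[C@]2(O)c1ccc(O)cc1 | target

## Step count and uncertain steps

Total: 15 steps. Longest linear sequence: 14 steps (kaempferol 1 to 25 through steps 1–8 and 10–15); step 9 prepares the second fragment.

**Step 13 (key step, proposed method).** The first event, acyl transfer from the 7-phenoxide to the 2-acylphenoxide, may be uphill and is pulled through only by the irreversible displacement. This lengthens the life of phenoxide 18, so three processes may compete: ionization of the C–Cl bond with loss of configuration, chlorine transfer from the chlorodicarbonyl to a phenoxide (reductive dechlorination plus ring chlorination), and attack of fluoride on the activated lactone. The fallback uses the known alkoxide-induced ring contraction, sets out from 17 and returns at 20. NaOMe (1 equiv) in MeOH/THF at −40 °C opens the lactone as the methyl ester, and the released phenoxide closes the furanone with inversion while the silyl ether stays on, giving methyl (2S)-2-(7-silyloxyflavonol-8-yl)-3-oxobenzofuran-2-carboxylate F1. HF·pyridine in THF then frees the 7-phenol to give hydroxy ester F2. Acid-catalysed lactonization (TsOH, toluene, 80 °C, molecular sieves to take up methanol) closes the five-membered lactone and gives 20. This separates desilylation from ring contraction and keeps the external nucleophile of the known reaction.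

**Step 12 (proposed method).** Facial discrimination may be poor for three reasons: uncatalysed chlorination of free 16 by NCS competes, the catalyst has to choose between two aryl rotamers whose exchange may be slow at 0 °C, and the free amine may open the lactone of 17 once 16 is consumed. The fallback sets out from 16 and returns at 17. NCS alone in CH2Cl2 gives the racemic chloride F3. Preparative chromatography on a polysaccharide chiral stationary phase with an alcohol-free eluent separates (3R)-17, which re-enters the route, from the (3S)-chloride F4. F4 is returned to 16 by reductive dechlorination with NaI in acetic acid, so the unwanted enantiomer is recycled. The configuration is assigned through the anomalous scattering of chlorine or by correlation with 25.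

**Step 14.** The alkoxide adduct may fragment in the retro-Claisen sense (cleavage of the C9'–C8' bond with expulsion of the benzofuranone enolate). A second addition to the liberated ketone or addition to the pyranone carbonyl may also occur. The fallback sets out from 20 and returns at 24. N,O-dimethylhydroxylamine (with Me3Al) opens the aryl lactone to the Weinreb amide with free 7-hydroxyl F5. Silylation (Et3SiCl, imidazole) gives the triethylsilyl ether F6. Aryllithium 22 adds to the amide, whose chelated adduct cannot fragment or add twice, and work-up gives the aryl ketone F7. HF·pyridine removes the silyl group, and the phenol closes onto the ketone to give 24.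

**Step 15.** Hydrogenolysis may not stop at the benzyl ethers: the benzylic C–O bonds at C8' and C2 may be cleaved, or the pyranone double bond saturated. The fallback sets out from 24 and returns at 25 without new intermediates. The ethers are cleaved by Lewis acid instead of by reduction, using BCl3 with pentamethylbenzene as cation scavenger in CH2Cl2 at −78 °C; the hemiketal, if ionized, is restored on aqueous work-up.

## Further compounds

F1 | step 13 | methyl (2S)-4,6-bis(benzyloxy)-2-[3,5-bis(benzyloxy)-2-(4-benzyloxyphenyl)-4-oxo-7-(triisopropylsilyloxy)-4H-chromen-8-yl]-3-oxo-2,3-dihydro-1-benzofuran-2-carboxylate | COC(=O)[C@]1(Oc2cc(OCc3ccccc3)cc(OCc3ccccc3)c2C1=O)c1c(O[Si](C(C)C)(C(C)C)C(C)C)cc(OCc2ccccc2)c2c(=O)c(OCc3ccccc3)c(-c3ccc(OCc4ccccc4)cc3)oc12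
F2 | step 13 | methyl (2S)-4,6-bis(benzyloxy)-2-[3,5-bis(benzyloxy)-2-(4-benzyloxyphenyl)-7-hydroxy-4-oxo-4H-chromen-8-yl]-3-oxo-2,3-dihydro-1-benzofuran-2-carboxylate | COC(=O)[C@]1(Oc2cc(OCc3ccccc3)cc(OCc3ccccc3)c2C1=O)c1c(O)cc(OCc2ccccc2)c2c(=O)c(OCc3ccccc3)c(-c3ccc(OCc4ccccc4)cc3)oc12
F3 | step 12 | racemic 5,7-bis(benzyloxy)-3-[3,5-bis(benzyloxy)-2-(4-benzyloxyphenyl)-4-oxo-7-(triisopropylsilyloxy)-4H-chromen-8-yl]-3-chlorochromane-2,4-dione | O=C1Oc2cc(OCc3ccccc3)cc(OCc3ccccc3)c2C(=O)C1(Cl)c1c(O[Si](C(C)C)(C(C)C)C(C)C)cc(OCc2ccccc2)c2c(=O)c(OCc3ccccc3)c(-c3ccc(OCc4ccccc4)cc3)oc12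
F4 | step 12 | (3S)-5,7-bis(benzyloxy)-3-[3,5-bis(benzyloxy)-2-(4-benzyloxyphenyl)-4-oxo-7-(triisopropylsilyloxy)-4H-chromen-8-yl]-3-chlorochromane-2,4-dione | O=C1Oc2cc(OCc3ccccc3)cc(OCc3ccccc3)c2C(=O)[C@@]1(Cl)c1c(O[Si](C(C)C)(C(C)C)C(C)C)cc(OCc2ccccc2)c2c(=O)c(OCc3ccccc3)c(-c3ccc(OCc4ccccc4)cc3)oc12
F5 | step 14 | (2S)-4,6-bis(benzyloxy)-2-[3,5-bis(benzyloxy)-2-(4-benzyloxyphenyl)-7-hydroxy-4-oxo-4H-chromen-8-yl]-N-methoxy-N-methyl-3-oxo-2,3-dihydro-1-benzofuran-2-carboxamide | CON(C)C(=O)[C@]1(Oc2cc(OCc3ccccc3)cc(OCc3ccccc3)c2C1=O)c1c(O)cc(OCc2ccccc2)c2c(=O)c(OCc3ccccc3)c(-c3ccc(OCc4ccccc4)cc3)oc12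
F6 | step 14 | (2S)-4,6-bis(benzyloxy)-2-[3,5-bis(benzyloxy)-2-(4-benzyloxyphenyl)-4-oxo-7-(triethylsilyloxy)-4H-chromen-8-yl]-N-methoxy-N-methyl-3-oxo-2,3-dihydro-1-benzofuran-2-carboxamide | CON(C)C(=O)[C@]1(Oc2cc(OCc3ccccc3)cc(OCc3ccccc3)c2C1=O)c1c(O[Si](CC)(CC)CC)cc(OCc2ccccc2)c2c(=O)c(OCc3ccccc3)c(-c3ccc(OCc4ccccc4)cc3)oc12
F7 | step 14 | (2R)-4,6-bis(benzyloxy)-2-(4-benzyloxybenzoyl)-2-[3,5-bis(benzyloxy)-2-(4-benzyloxyphenyl)-4-oxo-7-(triethylsilyloxy)-4H-chromen-8-yl]-1-benzofuran-3(2H)-one | O=C(c1ccc(OCc2ccccc2)cc1)[C@]1(Oc2cc(OCc3ccccc3)cc(OCc3ccccc3)c2C1=O)c1c(O[Si](CC)(CC)CC)cc(OCc2ccccc2)c2c(=O)c(OCc3ccccc3)c(-c3ccc(OCc4ccccc4)cc3)oc12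
F0 | step 15 | none | none
A1 | alternative 1 | 1-(4-benzyloxyphenyl)-2-diazo-2-[3,5,7-tris(benzyloxy)-2-(4-benzyloxyphenyl)-4-oxo-4H-chromen-8-yl]ethanone | [N-]=[N+]=C(C(=O)c1ccc(OCc2ccccc2)cc1)c1c(OCc2ccccc2)cc(OCc2ccccc2)c2c(=O)c(OCc3ccccc3)c(-c3ccc(OCc4ccccc4)cc3)oc12
A2 | alternative 1 | 4,6-bis(benzyloxy)-2-hydroxybenzaldehyde | O=Cc1c(O)cc(OCc2ccccc2)cc1OCc1ccccc1
A3 | alternative 1 | 2-(4-benzyloxybenzoyl)-4,6-bis(benzyloxy)-3-hydroxy-2-(tetra-O-benzylkaempferol-8-yl)-2,3-dihydrobenzofuran, hydroxyl cis to the aroyl group, C2 configured as in 25 | O[C@@H]1c2c(OCc3ccccc3)cc(OCc3ccccc3)cc2O[C@@]1(C(=O)c1ccc(OCc2ccccc2)cc1)c1c(OCc2ccccc2)cc(OCc2ccccc2)c2c(=O)c(OCc3ccccc3)c(-c3ccc(OCc4ccccc4)cc3)oc12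
A4 | alternative 2 | di-tert-butyl 2-[3,5-bis(benzyloxy)phenoxy]-2-[3,5-bis(benzyloxy)-2-(4-benzyloxyphenyl)-7-hydroxy-4-oxo-4H-chromen-8-yl]malonate | CC(C)(C)OC(=O)C(Oc1cc(OCc2ccccc2)cc(OCc2ccccc2)c1)(C(=O)OC(C)(C)C)c1c(O)cc(OCc2ccccc2)c2c(=O)c(OCc3ccccc3)c(-c3ccc(OCc4ccccc4)cc3)oc12
A5 | alternative 2 | tert-butyl 9-[3,5-bis(benzyloxy)phenoxy]-3,5-bis(benzyloxy)-2-(4-benzyloxyphenyl)-4,8-dioxo-8,9-dihydrofuro[2,3-h]chromene-9-carboxylate, C9 configured as C2 of 25 | CC(C)(C)OC(=O)[C@]1(Oc2cc(OCc3ccccc3)cc(OCc3ccccc3)c2)C(=O)Oc2cc(OCc3ccccc3)c3c(=O)c(OCc4ccccc4)c(-c4ccc(OCc5ccccc5)cc4)oc3c12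
A6 | alternative 3 | methyl (8R,9R)-3,5-bis(benzyloxy)-2,8-bis(4-benzyloxyphenyl)-9-hydroxy-8-methoxy-4-oxo-8,9-dihydrofuro[2,3-h]chromene-9-carboxylate | COC(=O)[C@@]1(O)c2c(cc(OCc3ccccc3)c3c(=O)c(OCc4ccccc4)c(-c4ccc(OCc5ccccc5)cc4)oc23)O[C@]1(OC)c1ccc(OCc2ccccc2)cc1
A7 | alternative 3 | 3,5-bis(benzyloxy)-2-(trimethylsilyl)phenyl trifluoromethanesulfonate | C[Si](C)(C)c1c(OCc2ccccc2)cc(OCc2ccccc2)cc1OS(=O)(=O)C(F)(F)F
A8 | alternative 3 | (2S,8'R)-4,6,3',5'-tetrakis(benzyloxy)-2',8'-bis(4-benzyloxyphenyl)-8'-methoxy-8'H-spiro[1-benzofuran-2,9'-furo[2,3-h]chromene]-3,4'-dione (hexa-O-benzyl methyl ketal of 25) | O=C1c2c(OCc3ccccc3)cc(OCc3ccccc3)cc2O[C@@]12c1c(cc(OCc3ccccc3)c3c(=O)c(OCc4ccccc4)c(-c4ccc(OCc5ccccc5)cc4)oc13)O[C@]2(OC)c1ccc(OCc2ccccc2)cc1
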